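**Plan**

- Retrosynthesis: the vanillate C6–O bond and the C9 carbinol (via a C9 ketone) are cut last. The seven-membered ring is then cut at C7–C8 and C9–C10, a rhodium (5+2) transform that gives a 1-(1-methoxyvinyl)bicyclo[3.1.0]hexane and a silylpropyne. The cyclopentane is cut at C4–C5 (samarium Reformatsky) and the cyclopropane is traced to geraniol.
- Forward: cyclopropane (C1, C5, C10) from geraniol, then ring A (cyclopentane C1–C5), then ring B (cycloheptadiene C1, C5–C10) by the (5+2) cycloaddition, then oxidation-level changes, acylation and C9 reduction.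
- Enabling feature: C1 is a methyl-bearing quaternary carbon bonded to both the ring-fusion carbon C5 and the C10 methylene, and C5 carries the oxygenated C6. C1–C5–C10 can therefore be a cyclopropane with C7=C6(OMe) as its vinyl group, a five-carbon unit that takes up the alkyne carbons C8 and C9.
- Stereochemistry: C1 by Charette cyclopropanation (reagent control); C4 by a chelated samarium enolate; C5 by protonation to the trans-fused ketol; C6 by hydroxyl-directed hydride delivery; C9 by hydride attack anti to the C1 methyl.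

Key step: step 9

Remark: atoms are named C1 (quaternary, CH3), C2, C3, C4 (carbinol with isopropyl), C5 (ring-fusion CH), C6 (ester carbon), C7=C8 (CH3 on C8), C9 (carbinol), C10 (CH2); azulene locants 8a, 1, 2, 3, 3a, 4, 5, 6, 7, 8 correspond to C1–C10; β is the face of the C1 methyl.
Remark: the facial sense of the dioxaborolane-controlled cyclopropanation is assigned by analogy with (E)-cinnamyl alcohol; geraniol, 10, 11 and 18 are taken as purchased.

**Step 1**
Reactants: 1 geraniol, (2E)-3,7-dimethylocta-2,6-dien-1-ol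
Product: 2 [(1R,2R)-2-methyl-2-(4-methylpent-3-en-1-yl)cyclopropyl]methanol
Conditions: Zn(CH2I)2·DME (from Et2Zn and CH2I2), (4S,5S)-2-butyl-N,N,N',N'-tetramethyl-1,3,2-dioxaborolane-4,5-dicarboxamide (1.2 equiv), CH2Cl2, −10 °C to rt
Reagents that add atoms: diiodomethane, ICI
Why: Charette asymmetric Simmons–Smith cyclopropanation, in which the zinc alkoxide bound to the chiral dioxaborolane delivers CH2 to one face of the allylic alkene only (the remote alkene has no directing group), should set the C1 quaternary centre and, from the E-alkene, the trans cyclopropane.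

**Step 2**
Reactants: 2 [(1R,2R)-2-methyl-2-(4-methylpent-3-en-1-yl)cyclopropyl]methanol
Product: 3 (1R,2R)-2-methyl-2-(4-methylpent-3-en-1-yl)cyclopropane-1-carboxylic acid
Conditions: TEMPO (0.2 equiv), PhI(OAc)2 (2.2 equiv), MeCN/H2O 1:1, rt
Reagents that add atoms: water, O
Why: Oxoammonium (TEMPO) oxidation of the primary alcohol through the aldehyde hydrate to the acid should leave the trisubstituted alkene and the cyclopropane untouched.

**Step 3**
Reactants: 3 (1R,2R)-2-methyl-2-(4-methylpent-3-en-1-yl)cyclopropane-1-carboxylic acid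
Product: 4 methyl (1R,2R)-2-methyl-2-(4-methylpent-3-en-1-yl)cyclopropane-1-carboxylate
Conditions: MeI, K2CO3, DMF, rt
Reagents that add atoms: iodomethane, CI
Why: O-alkylation of the carboxylate (SN2) gives the methyl ester without touching either stereocentre.

**Step 4**
Reactants: 4 methyl (1R,2R)-2-methyl-2-(4-methylpent-3-en-1-yl)cyclopropane-1-carboxylate
Product: 5 methyl (1RS,2R)-1-bromo-2-methyl-2-(4-methylpent-3-en-1-yl)cyclopropane-1-carboxylate
Conditions: LiN(iPr)2, THF, −78 °C; then BrCCl2CCl2Br, −78 °C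
Reagents that add atoms: 1,2-dibromo-1,1,2,2-tetrachloroethane, BrC(Cl)(Cl)C(Cl)(Cl)Br
Why: Electrophilic bromination of the cyclopropyl ester enolate (Claisen self-condensation is slowed by the adjacent quaternary carbon) puts a reducible C–Br bond on C5, whose configuration is irrelevant because it becomes an enolate again in step 6.

**Step 5**
Reactants: 5 methyl (1RS,2R)-1-bromo-2-methyl-2-(4-methylpent-3-en-1-yl)cyclopropane-1-carboxylate
Product: 7 methyl (1RS,2R)-1-bromo-2-methyl-2-(4-methyl-3-oxopentyl)cyclopropane-1-carboxylate, via alkylborane 6 (not isolated)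
Conditions: BH3·SMe2, THF, 0 °C; then 4-methylmorpholine N-oxide, nPr4N[RuO4] (5 mol %), 4 Å sieves, CH2Cl2, rt
Reagents that add atoms: 4-methylmorpholine N-oxide, C[N+]1([O-])CCOCC1
Why: Anti-Markovnikov hydroboration places boron on C4 and the one-pot amine-oxide/perruthenate oxidation of the organoborane should give the isopropyl ketone, with the hindered bromo ester inert.

**Step 6**
Reactants: 7 methyl (1RS,2R)-1-bromo-2-methyl-2-(4-methyl-3-oxopentyl)cyclopropane-1-carboxylate
Product: 8 methyl (1R,2R,5R)-2-hydroxy-5-methyl-2-(propan-2-yl)bicyclo[3.1.0]hexane-1-carboxylate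
Conditions: SmI2 (2.5 equiv), THF, −78 °C; aq. work-up
Reagents that add atoms: none
Why: Samarium Reformatsky-type aldol cyclisation: divalent samarium reduces the C–Br bond to an enolate planar at C5 (both epimers of 7 converge), the enolate carbon attacks the tethered ketone 5-exo-trig on the only possible (cis-fused) face, and chelation of trivalent samarium between enolate and ketone oxygens places the new hydroxyl cis to the ester and trans to the cyclopropane CH2, which sets C4.

**Step 7**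
Reactants: 8 methyl (1R,2R,5R)-2-hydroxy-5-methyl-2-(propan-2-yl)bicyclo[3.1.0]hexane-1-carboxylate
Product: 9 (1R,2R,5R)-1-(1-methoxyethenyl)-5-methyl-2-(propan-2-yl)bicyclo[3.1.0]hexan-2-ol
Conditions: Cp2Ti(μ-CH2)(μ-Cl)AlMe2 (3 equiv), pyridine, THF/toluene, −40 °C to rt; aq. NaOH
Reagents that add atoms: Tebbe reagent Cp2Ti(μ-CH2)(μ-Cl)AlMe2, C[Al-]1(C)C[Ti]([Cl+]1)(C2C=CC=C2)C3C=CC=C3
Why: Tebbe methylenation of the hindered ester carbonyl (titanium carbene, oxatitanacyclobutane, cycloreversion) should give the methyl enol ether that activates the vinylcyclopropane, the tertiary hydroxyl only consuming extra reagent.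

**Step 8**
Reactants: 10 prop-1-yn-1-ylmagnesium bromide; 11 benzyl(chloro)dimethylsilane
Product: 12 benzyl(dimethyl)(prop-1-yn-1-yl)silane
Conditions: THF, 0 °C to rt
Reagents that add atoms: none
Why: Substitution at silicon by the alkynyl Grignard reagent gives the silylalkyne whose benzylsilyl group later steers regiochemistry and becomes the C9 oxygen.

**Step 9**
Reactants: 9 (1R,2R,5R)-1-(1-methoxyethenyl)-5-methyl-2-(propan-2-yl)bicyclo[3.1.0]hexan-2-ol; 12 benzyl(dimethyl)(prop-1-yn-1-yl)silane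
Product: 13 (3R,8aR)-7-[benzyl(dimethyl)silyl]-4-methoxy-6,8a-dimethyl-3-(propan-2-yl)-1,2,3,5,8,8a-hexahydroazulen-3-ol
Conditions: [Rh(CO)2Cl]2 (5 mol %), 12 (1.5 equiv), 2,6-di-tert-butyl-4-methylpyridine (10 mol %), ClCH2CH2Cl, 80 °C
Reagents that add atoms: none
Why: Rhodium-catalysed (5+2) cycloaddition of a vinylcyclopropane with an alkyne: monovalent rhodium binds the methoxyvinyl group and cleaves the cyclopropane C5–C10 bond to a σ-alkyl/π-allyl rhodacycle (allyl C5–C6–C7, Rh–C10), the alkyne inserts at the unsubstituted allyl terminus C7 (new C7–C8 bond) and reductive elimination from the eight-membered rhodacycle forms the C9–C10 bond. The closest known reactions are intermolecular (5+2) cycloadditions of alkoxy- and alkyl-substituted vinylcyclopropanes with silyl alkynes under [Rh(CO)2Cl]2. Ring B is closed by this two-bond annulation, the C9–C10 bond arising in the ring-closing reductive elimination. No new sp3 stereocentre is formed: C5 becomes an enol ether carbon, and C1 and C4 are carried through because no bond to them is broken. The step needs cleavage of C5–C10 rather than C5–C1, which should follow because C10 is an unsubstituted CH2 whereas C1 is quaternary (a tertiary alkyl–rhodium and a bridged ring would result), and C1 has no hydrogen so the alkyl–rhodium cannot β-eliminate. It also needs silicon on C9, which the bulky SiMe2Bn group should secure by sitting distal to the first-formed C7–C8 bond.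

**Step 10**
Reactants: 13 (3R,8aR)-7-[benzyl(dimethyl)silyl]-4-methoxy-6,8a-dimethyl-3-(propan-2-yl)-1,2,3,5,8,8a-hexahydroazulen-3-ol
Product: 15 (3R,3aS,4S,8aR)-7-[benzyl(dimethyl)silyl]-6,8a-dimethyl-3-(propan-2-yl)-1,2,3,3a,4,5,8,8a-octahydroazulene-3,4-diol, via ketol 14 (not isolated)
Conditions: 0.5 M aq. oxalic acid, THF, 0 °C to rt; then Me4NBH(OAc)3, AcOH/MeCN, −30 °C
Reagents that add atoms: water, O
Why: Mild enol ether hydrolysis followed by Evans–Saksena reduction: C5 protonation under equilibrating conditions should give the trans-fused ketol (C6 carbonyl cis to and hydrogen-bonded with the C4 hydroxyl, trans to the isopropyl group), and the acetoxyborohydride bound to the C4 oxygen then delivers hydride to the β face of C6, giving the anti-1,3-diol (6α-OH) before the ketol can dehydrate.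

**Step 11**
Reactants: 15 (3R,3aS,4S,8aR)-7-[benzyl(dimethyl)silyl]-6,8a-dimethyl-3-(propan-2-yl)-1,2,3,3a,4,5,8,8a-octahydroazulene-3,4-diol
Product: 17 (3R,3aS,4S,8aR)-3,4-dihydroxy-6,8a-dimethyl-3-(propan-2-yl)-2,3,3a,4,5,6,8,8a-octahydroazulen-7(1H)-one, via silanol 16 (not isolated)
Conditions: Bu4NF, THF, 0 °C; then KHCO3, 30% H2O2, MeOH, rt
Reagents that add atoms: hydrogen peroxide, OO
Why: Tamao–Fleming oxidation: fluoride removes the benzyl group from silicon, and peroxide-induced 1,2-migration of the alkenyl group from silicon to oxygen gives the C9 enol and hence the C9 ketone exactly where silicon stood, the C8 epimers formed being erased in step 13.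

**Step 12**
Reactants: 17 (3R,3aS,4S,8aR)-3,4-dihydroxy-6,8a-dimethyl-3-(propan-2-yl)-2,3,3a,4,5,6,8,8a-octahydroazulen-7(1H)-one; 18 4-acetoxy-3-methoxybenzoic acid
Product: 19 [(3R,3aS,4S,8aR)-3-hydroxy-6,8a-dimethyl-7-oxo-3-(propan-2-yl)decahydroazulen-4-yl] 4-acetoxy-3-methoxybenzoate
Conditions: EDC·HCl, DMAP (0.2 equiv), CH2Cl2, 0 °C to rt
Reagents that add atoms: none
Why: Steglich esterification acylates only the secondary C6 hydroxyl because the C4 hydroxyl is tertiary and hindered, and no stereocentre is touched.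

**Step 13**
Reactants: 19 [(3R,3aS,4S,8aR)-3-hydroxy-6,8a-dimethyl-7-oxo-3-(propan-2-yl)decahydroazulen-4-yl] 4-acetoxy-3-methoxybenzoate
Product: 20 [(3R,3aS,4S,8aR)-3-hydroxy-6,8a-dimethyl-7-oxo-3-(propan-2-yl)-1,2,3,3a,4,7,8,8a-octahydroazulen-4-yl] 4-acetoxy-3-methoxybenzoate
Conditions: 2-iodoxybenzoic acid (2.5 equiv), DMSO, 70 °C
Reagents that add atoms: none
Why: Ketone dehydrogenation with 2-iodoxybenzoic acid through the enol can only desaturate the C8 side, because the other α-carbon C10 adjoins the hydrogen-free quaternary C1, so the C7=C8 enone should form and the C8 epimers converge.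

**Step 14**
Reactants: 20 [(3R,3aS,4S,8aR)-3-hydroxy-6,8a-dimethyl-7-oxo-3-(propan-2-yl)-1,2,3,3a,4,7,8,8a-octahydroazulen-4-yl] 4-acetoxy-3-methoxybenzoate
Product: 22 CNP0189996.3 [(3R,3aS,4S,7R,8aR)-3,7-dihydroxy-6,8a-dimethyl-3-(propan-2-yl)-1,2,3,3a,4,7,8,8a-octahydroazulen-4-yl] 4-hydroxy-3-methoxybenzoate, via allylic alcohol 21 (not isolated)
Conditions: NaBH4, CeCl3·7H2O, MeOH, −78 °C; then K2CO3, MeOH, 0 °C
Reagents that add atoms: none
Why: Luche 1,2-reduction with hydride attack on C9 from the α face, anti to the C1 methyl that shields the β face across C10, should give the 9β-alcohol, and carbonate-catalysed methanolysis then removes only the phenolic acetate, which cleaves far faster than the hindered secondary benzoate.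

**Compound list**

1 | geraniol, (2E)-3,7-dimethylocta-2,6-dien-1-ol | OC/C=C(C)/CCC=C(C)C | starting material
2 | [(1R,2R)-2-methyl-2-(4-methylpent-3-en-1-yl)cyclopropyl]methanol | OC[C@@H]1C[C@@]1(C)CCC=C(C)C | intermediate
3 | (1R,2R)-2-methyl-2-(4-methylpent-3-en-1-yl)cyclopropane-1-carboxylic acid | OC(=O)[C@@H]1C[C@@]1(C)CCC=C(C)C | intermediate
4 | methyl (1R,2R)-2-methyl-2-(4-methylpent-3-en-1-yl)cyclopropane-1-carboxylate | COC(=O)[C@@H]1C[C@@]1(C)CCC=C(C)C | intermediate
5 | methyl (1RS,2R)-1-bromo-2-methyl-2-(4-methylpent-3-en-1-yl)cyclopropane-1-carboxylate, epimers at the bromine-bearing carbon | COC(=O)C1(Br)C[C@@]1(C)CCC=C(C)C | intermediate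
6 | methyl (1RS,2R)-2-(3-boranyl-4-methylpentyl)-1-bromo-2-methylcyclopropane-1-carboxylate, alkylborane, not isolated | COC(=O)C1(Br)C[C@@]1(C)CCC(B)C(C)C | intermediate
7 | methyl (1RS,2R)-1-bromo-2-methyl-2-(4-methyl-3-oxopentyl)cyclopropane-1-carboxylate | COC(=O)C1(Br)C[C@@]1(C)CCC(=O)C(C)C | intermediate
8 | methyl (1R,2R,5R)-2-hydroxy-5-methyl-2-(propan-2-yl)bicyclo[3.1.0]hexane-1-carboxylate, hydroxyl cis to the ester and trans to the cyclopropane CH2 | COC(=O)[C@]12C[C@@]1(C)CC[C@@]2(O)C(C)C | intermediate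
9 | (1R,2R,5R)-1-(1-methoxyethenyl)-5-methyl-2-(propan-2-yl)bicyclo[3.1.0]hexan-2-ol | COC(=C)[C@]12C[C@@]1(C)CC[C@@]2(O)C(C)C | intermediate
10 | prop-1-yn-1-ylmagnesium bromide | CC#C[Mg]Br | starting material
11 | benzyl(chloro)dimethylsilane | C[Si](C)(Cl)Cc1ccccc1 | starting material
12 | benzyl(dimethyl)(prop-1-yn-1-yl)silane | CC#C[Si](C)(C)Cc1ccccc1 | intermediate
13 | (3R,8aR)-7-[benzyl(dimethyl)silyl]-4-methoxy-6,8a-dimethyl-3-(propan-2-yl)-1,2,3,5,8,8a-hexahydroazulen-3-ol, C5=C6 enol ether and C8=C9 vinylsilane | COC1=C2[C@](O)(C(C)C)CC[C@]2(C)CC([Si](C)(C)Cc3ccccc3)=C(C)C1 | intermediate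
14 | (3R,3aR,8aR)-7-[benzyl(dimethyl)silyl]-3-hydroxy-6,8a-dimethyl-3-(propan-2-yl)-2,3,3a,5,8,8a-hexahydroazulen-4(1H)-one, trans-fused ketol, not isolated | O=C1CC(C)=C([Si](C)(C)Cc2ccccc2)C[C@@]3(C)CC[C@@](O)(C(C)C)[C@H]13 | intermediate
15 | (3R,3aS,4S,8aR)-7-[benzyl(dimethyl)silyl]-6,8a-dimethyl-3-(propan-2-yl)-1,2,3,3a,4,5,8,8a-octahydroazulene-3,4-diol | O[C@H]1CC(C)=C([Si](C)(C)Cc2ccccc2)C[C@@]3(C)CC[C@@](O)(C(C)C)[C@H]13 | intermediate
16 | (3R,3aS,4S,8aR)-7-[hydroxy(dimethyl)silyl]-6,8a-dimethyl-3-(propan-2-yl)-1,2,3,3a,4,5,8,8a-octahydroazulene-3,4-diol, silanol, not isolated | O[C@H]1CC(C)=C([Si](C)(C)O)C[C@@]2(C)CC[C@@](O)(C(C)C)[C@H]12 | intermediate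
17 | (3R,3aS,4S,8aR)-3,4-dihydroxy-6,8a-dimethyl-3-(propan-2-yl)-2,3,3a,4,5,6,8,8a-octahydroazulen-7(1H)-one, both C8 epimers | O[C@H]1CC(C)C(=O)C[C@@]2(C)CC[C@@](O)(C(C)C)[C@H]12 | intermediate
18 | 4-acetoxy-3-methoxybenzoic acid | CC(=O)Oc1ccc(cc1OC)C(O)=O | starting material
19 | [(3R,3aS,4S,8aR)-3-hydroxy-6,8a-dimethyl-7-oxo-3-(propan-2-yl)decahydroazulen-4-yl] 4-acetoxy-3-methoxybenzoate, both C8 epimers | COc1cc(C(=O)O[C@H]2CC(C)C(=O)C[C@@]3(C)CC[C@@](O)(C(C)C)[C@H]23)ccc1OC(C)=O | intermediate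
20 | [(3R,3aS,4S,8aR)-3-hydroxy-6,8a-dimethyl-7-oxo-3-(propan-2-yl)-1,2,3,3a,4,7,8,8a-octahydroazulen-4-yl] 4-acetoxy-3-methoxybenzoate | COc1cc(C(=O)O[C@H]2C=C(C)C(=O)C[C@@]3(C)CC[C@@](O)(C(C)C)[C@H]23)ccc1OC(C)=O | intermediate
21 | [(3R,3aS,4S,7R,8aR)-3,7-dihydroxy-6,8a-dimethyl-3-(propan-2-yl)-1,2,3,3a,4,7,8,8a-octahydroazulen-4-yl] 4-acetoxy-3-methoxybenzoate, not isolated | COc1cc(C(=O)O[C@H]2C=C(C)[C@H](O)C[C@@]3(C)CC[C@@](O)(C(C)C)[C@H]23)ccc1OC(C)=O | intermediate
22 | CNP0189996.3, [(3R,3aS,4S,7R,8aR)-3,7-dihydroxy-6,8a-dimethyl-3-(propan-2-yl)-1,2,3,3a,4,7,8,8a-octahydroazulen-4-yl] 4-hydroxy-3-methoxybenzoate | COc1cc(C(=O)O[C@H]2C=C(C)[C@H](O)C[C@@]3(C)CC[C@@](O)(C(C)C)[C@H]23)ccc1O | target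

**Step count**

Total: 14 steps. Longest linear sequence: 13 steps (steps 1–7 and 9–14, from geraniol).

**Steps most likely to fail**

1. Step 9. The oxidative opening of the fully substituted, ring-fused cyclopropane may be sluggish, or alkyne insertion with the bulky benzylsilyl alkyne may be slow or poorly regioselective. Fallback, setting out from 9 and returning at 17: run the cycloaddition with commercial 1-(trimethylsilyl)propyne to give the trimethylsilyl cycloadduct F1. Hydrolyse its enol ether as in step 10 to the trimethylsilyl ketol F2 and reduce this with Me4NBH(OAc)3 to the vinylsilane diol F3. Epoxidise the vinylsilane (mCPBA, NaHCO3, CH2Cl2) to the α,β-epoxysilane F4 and open it with 10% H2SO4 in MeOH (epoxysilane-to-ketone conversion), which gives 17 and replaces the Tamao–Fleming oxidation.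

2. Step 10. C5 may be protonated from the wrong face (cis-fused ketol), or the tertiary hydroxyl may be lost by acid-induced dehydration before reduction. Fallback, setting out from 8 and returning at 15: avoid the C6 ketone altogether. Reduce 8 with iBu2AlH (−78 °C) to the aldehyde F5 and methylenate it (Ph3P=CH2) to the vinylcyclopropane F6. Carry out the same [Rh(CO)2Cl]2-catalysed cycloaddition with 12 to the 1,4-diene F7. Hydroborate the C5=C6 alkene (9-BBN; NaBO3·4H2O) from the face anti to the C1 methyl, which adds H5 and the 6-hydroxyl syn on the α face and gives 15.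

3. Step 14. Hydride addition to C9 may show poor facial selectivity and give the 9α-alcohol. Fallback, setting out from 20 and returning at 22: stop after the reduction and separate the 9α-epimer F8. Invert C9 by Mitsunobu reaction with 4-nitrobenzoic acid (PPh3, DIAD) to the 9β-(4-nitrobenzoate) F9. Methanolyse the 4-nitrobenzoate and the aryl acetate together (K2CO3, MeOH, 0 °C) to reach 22.

**Further compounds**

F1 | step 9 | (3R,8aR)-4-methoxy-6,8a-dimethyl-3-(propan-2-yl)-7-(trimethylsilyl)-1,2,3,5,8,8a-hexahydroazulen-3-ol | COC1=C2[C@](O)(C(C)C)CC[C@]2(C)CC([Si](C)(C)C)=C(C)C1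
F2 | step 9 | (3R,3aR,8aR)-3-hydroxy-6,8a-dimethyl-3-(propan-2-yl)-7-(trimethylsilyl)-2,3,3a,5,8,8a-hexahydroazulen-4(1H)-one | O=C1CC(C)=C([Si](C)(C)C)C[C@@]2(C)CC[C@@](O)(C(C)C)[C@H]12
F3 | step 9 | (3R,3aS,4S,8aR)-6,8a-dimethyl-3-(propan-2-yl)-7-(trimethylsilyl)-1,2,3,3a,4,5,8,8a-octahydroazulene-3,4-diol | O[C@H]1CC(C)=C([Si](C)(C)C)C[C@@]2(C)CC[C@@](O)(C(C)C)[C@H]12
F4 | step 9 | C8–C9 epoxide of F3 (α,β-epoxysilane, either epoxide face) | O[C@H]1CC2(C)OC2([Si](C)(C)C)C[C@@]3(C)CC[C@@](O)(C(C)C)[C@H]13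
F5 | step 10 | (1R,2R,5R)-2-hydroxy-5-methyl-2-(propan-2-yl)bicyclo[3.1.0]hexane-1-carbaldehyde | O=C[C@]12C[C@@]1(C)CC[C@@]2(O)C(C)C
F6 | step 10 | (1R,2R,5R)-1-ethenyl-5-methyl-2-(propan-2-yl)bicyclo[3.1.0]hexan-2-ol | C=C[C@]12C[C@@]1(C)CC[C@@]2(O)C(C)C
F7 | step 10 | (3R,8aR)-7-[benzyl(dimethyl)silyl]-6,8a-dimethyl-3-(propan-2-yl)-1,2,3,5,8,8a-hexahydroazulen-3-ol (C5=C6 and C8=C9 diene) | C1=C2[C@](O)(C(C)C)CC[C@]2(C)CC([Si](C)(C)Cc3ccccc3)=C(C)C1
F8 | step 14 | 9α-epimer of 21, [(3R,3aS,4S,7S,8aR)-3,7-dihydroxy-6,8a-dimethyl-3-(propan-2-yl)-1,2,3,3a,4,7,8,8a-octahydroazulen-4-yl] 4-acetoxy-3-methoxybenzoate | COc1cc(C(=O)O[C@H]2C=C(C)[C@@H](O)C[C@@]3(C)CC[C@@](O)(C(C)C)[C@H]23)ccc1OC(C)=O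
F9 | step 14 | 9β-(4-nitrobenzoate) of 21 | COc1cc(C(=O)O[C@H]2C=C(C)[C@H](OC(=O)c4ccc(cc4)[N+]([O-])=O)C[C@@]3(C)CC[C@@](O)(C(C)C)[C@H]23)ccc1OC(C)=O
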